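(Readings and results come from a simulation from invented constants; noise was put on by code.)

If the protonated nucleophile has to lose its proton to free base before it can attack, and each product sets free one acid that free base or nucleophile must take up, then I can count what is left rather than what is made. I took that as my working assumption. With x as the part of the solid electrophile turned into product, the nucleophile left in equivalents is the smaller of two amounts: the protonated charge minus x, and the base charge minus two x. On this count it reaches zero at the ceiling X, the smaller of the protonated charge and half the base charge, which for summer is 40.0%.

| setting | Wednesday's | Thursday's | summer | autumn | dusk |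
|---|---|---|---|---|---|
| solid electrophile | 0.66 M | 0.66 M | 0.66 M | 0.66 M | 0.66 M |
| free base | 0.90 equiv | 3.6 equiv | 0.800 equiv | 1.60 equiv | 3.20 equiv |
| protonated nucleophile | 0.90 equiv | 0.90 equiv | 0.900 equiv | 0.900 equiv | 0.900 equiv |
| remark | run made earlier | run made earlier |  |  |  |
| time |  |  | 2.0 min | 2.0 min | 2.0 min |

| run | time / s | solid electrophile / % | product / % |
|---|---|---|---|
| Wednesday's | 10.0 | 94.6 | 2.6 |
| Wednesday's | 12.0 | 92.5 | 5.2 |
| Wednesday's | 20.0 | 90.7 | 5.4 |
| Wednesday's | 30.0 | 87.4 | 10.3 |
| Wednesday's | 50.0 | 81.1 | 17.6 |
| Wednesday's | 80.0 | 70.3 | 23.6 |
| Thursday's | 10.0 | 94.8 | 3.7 |
| Thursday's | 12.0 | 95.1 | 3.2 |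
| Thursday's | 20.0 | 91.0 | 7.0 |
| Thursday's | 30.0 | 87.1 | 10.8 |
| Thursday's | 50.0 | 78.2 | 17.9 |
| Thursday's | 80.0 | 68.0 | 27.4 |

(standard deviation of a reading: 1 percentage point)

- the analysis behind the earlier runs scatters by 1 percentage point, standard deviation
- at the start none of the solid electrophile is in solution
- what has only dissolved of solid electrophile counts as not reacted

* part of the solid electrophile that has reacted (what has only dissolved counts as not reacted) at the end, summer
* part of the solid electrophile that has reacted (what has only dissolved counts as not reacted) at the end, autumn
* part of the solid electrophile that has reacted (what has only dissolved counts as not reacted) at the end, dusk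
* what raising the equivalents of free base from its lowest to its highest value here does to the part of the solid electrophile that has reacted (what has only dissolved counts as not reacted) (changes below 5 percentage points count as none) (no change / it rises / it falls)

Two numbers looked contradictory. Wednesday's ceiling was 45.0% and Thursday's 90.0%, yet at 80.0 s their product readings were close, 23.6% and 27.4%. The reckoning cleared this up: a ceiling bounds how far a flask can go, not how fast it sets out, and by its last product reading Wednesday's run had used 52.4% of its ceiling.

At Thursday's pace, a straight line gave 41.1% by 2.0 min. Autumn's ceiling is 80.0% and dusk's 90.0%; the line stands at 51.4% of the first and 45.7% of the second, so I kept the line for both. In summer the same pace meets the ceiling after 117 s, about the whole run. I therefore let the pace in summer fall with the fraction of ceiling left, which gave 25.7%.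

The forecast said 39% for summer, 41% for autumn and 41% for dusk, trend no change, holding that “the rate is essentially zero order in free base”. It agreed with my reckoning on autumn and dusk and parted from it on summer.

The simulation gave 29.3% for summer, 40.6% for autumn and 40.7% for dusk, trend it rises, by 11 percentage points.

    electrophile + nucleophile ⇌ acid set free + product (K = 2.80, k = 0.270 M⁻¹ s⁻¹)
    nucleophile + acid set free ⇌ protonated nucleophile, settled at all times (K = 78.0 M⁻¹)
    acid set free + free base ⇌ salt of the base, settled at all times (K = 71000 M⁻¹)
    solid electrophile ⇌ electrophile, rate k4*(cs4 - [electrophile]) while solid is left; crystals form when [electrophile] > cs4 (solubility = 32.0 mM, k = 0.180 s⁻¹)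

In summer at 2.00 min, the step of electrophile with nucleophile had a relaxation half-life, both ways together, of 0.163 min, far shorter than the 2.0 min run. Free base, the limiting reagent, stood at 0.073% of its charge. The neighbour that is summer left until 8.0 min keeps the ceiling 40.0%, and the fraction left gives 39.3%; the computed result is 35.6%.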